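**Retrosynthetic overview**

1. Marchantin H (15) ⇐ its tri-O-methyl ether 14 by one global BBr3 demethylation. The four benzene rings (A, the phenol ring; B, para-linked; C, the catechol ring; D, meta-linked) are all bought, so the only ring formed is the 18-membered macrocycle.
2. 14 ⇐ open-chain bromo styrene 12, by cutting the bond from ring A (the carbon para to the ring A hydroxyl and meta to the ring A–O–ring B oxygen) to its benzylic CH2. A one-pot hydroboration/B-alkyl Suzuki–Miyaura macrocyclisation closes the macrocycle last.
3. Enabling feature: that ring A carbon is the bromine-bearing carbon of commercial 5-bromo-2-methoxyphenol, and its CH2 partner is homobenzylic to ring D, i.e. the terminal carbon of a 3-vinylphenyl ether, exactly where anti-Markovnikov hydroboration places boron.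
4. 12 ⇐ bromo iodo bibenzyl 11 (iodine-selective vinylation) ⇐ Wittig olefination/diimide reduction joining ring A–B phosphonium salt 5 and ring C–D aldehyde 8 (ring B–ring C ethano bridge).
5. 5 and 8 ⇐ two SNAr diaryl ether formations, 1 + 2 (ring A–O–ring B) and 6 + 7 (ring C–O–ring D). Order of ring formation: none before step 8, the macrocycle in step 8.

Key step: step 8

Remark on the chemistry: the target has no stereocentre, and the flexible 18-membered ring is assumed to have no configurationally stable planar or axial chirality, so no stereocontrol is planned. Alkene 10 is carried as an E/Z mixture because step 6 removes the double bond.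

**Route**

Step 1
Reactants: 1 5-bromo-2-methoxyphenol; 2 4-fluorobenzaldehyde
Product: 3 4-(5-bromo-2-methoxyphenoxy)benzaldehyde
Conditions: K2CO3, DMF, 140 °C
Reagents that add atoms: none
Why: Nucleophilic aromatic substitution (SNAr): the para-formyl group stabilises the Meisenheimer adduct of 2 so that the phenoxide of 1 displaces fluoride, while the C–Br bond of 1 has no such activation and stays intact.

Step 2
Reactants: 3 4-(5-bromo-2-methoxyphenoxy)benzaldehyde
Product: 4 [4-(5-bromo-2-methoxyphenoxy)phenyl]methanol
Conditions: NaBH4, MeOH/THF, 0 °C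
Reagents that add atoms: none
Why: Hydride reduction of an aryl aldehyde with NaBH4, a reagent that leaves the aryl bromide and the diaryl ether untouched.

Step 3
Reactants: 4 [4-(5-bromo-2-methoxyphenoxy)phenyl]methanol
Product: 5 {[4-(5-bromo-2-methoxyphenoxy)phenyl]methyl}triphenylphosphonium bromide
Conditions: PPh3·HBr, MeCN, reflux
Reagents that add atoms: triphenylphosphine hydrobromide, [Br-].c1ccc(cc1)[PH+](c1ccccc1)c1ccccc1
Why: Acid-mediated nucleophilic substitution of a benzylic alcohol by PPh3 (protonation by HBr, loss of water from the para-aryloxy-stabilised benzylic position, capture by phosphorus), the standard one-step phosphonium salt formation that avoids a separate benzylic bromide.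

Step 4
Reactants: 6 2-fluoro-3,4-dimethoxybenzaldehyde; 7 3-iodophenol
Product: 8 2-(3-iodophenoxy)-3,4-dimethoxybenzaldehyde
Conditions: Cs2CO3, DMSO, 110 °C
Reagents that add atoms: none
Why: Nucleophilic aromatic substitution (SNAr): the ortho-formyl group activates the C–F bond of 6 toward the cesium phenoxide of 7, and in the absence of a transition metal the C–I bond is inert.

Step 5
Reactants: 5 {[4-(5-bromo-2-methoxyphenoxy)phenyl]methyl}triphenylphosphonium bromide; 8 2-(3-iodophenoxy)-3,4-dimethoxybenzaldehyde
Product: 10 4-bromo-2-{4-[2-(2-(3-iodophenoxy)-3,4-dimethoxyphenyl)ethenyl]phenoxy}-1-methoxybenzene (E/Z mixture), via phosphorus ylide 9 (not isolated)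
Conditions: KOtBu, THF, 0 °C; then 8, 0 °C to rt
Reagents that add atoms: none
Why: Wittig olefination of the non-enolisable aldehyde 8 with the semi-stabilised benzylic ylide 9; the double-bond geometry is of no consequence because step 6 saturates it.

Step 6
Reactants: 10 4-bromo-2-{4-[2-(2-(3-iodophenoxy)-3,4-dimethoxyphenyl)ethenyl]phenoxy}-1-methoxybenzene (E/Z mixture)
Product: 11 4-bromo-2-{4-[2-(2-(3-iodophenoxy)-3,4-dimethoxyphenyl)ethyl]phenoxy}-1-methoxybenzene
Conditions: TsNHNH2 (excess), NaOAc, THF/H2O, reflux
Reagents that add atoms: none
Why: Diimide reduction: HN=NH released from the sulfonyl hydrazide transfers two hydrogens to the stilbene in a concerted syn fashion, which saturates the C=C bond without the C–Br and C–I hydrogenolysis that a heterogeneous palladium hydrogenation would risk.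

Step 7
Reactants: 11 4-bromo-2-{4-[2-(2-(3-iodophenoxy)-3,4-dimethoxyphenyl)ethyl]phenoxy}-1-methoxybenzene
Product: 12 4-bromo-2-{4-[2-(2-(3-ethenylphenoxy)-3,4-dimethoxyphenyl)ethyl]phenoxy}-1-methoxybenzene
Conditions: CH2=CHBF3K (1.05 equiv), PdCl2 (2 mol%), PPh3 (6 mol%), Cs2CO3, THF/H2O 9:1, 60 °C
Reagents that add atoms: potassium vinyltrifluoroborate, [K+].C=C[B-](F)(F)F
Why: Chemoselective Suzuki–Miyaura vinylation: oxidative addition of zerovalent palladium to the C–I bond of ring D is much faster than to the electron-rich C–Br bond of ring A (para to methoxy), so with a slight excess of the vinylboron reagent at moderate temperature only iodine should be exchanged.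

Step 8
Reactants: 12 4-bromo-2-{4-[2-(2-(3-ethenylphenoxy)-3,4-dimethoxyphenyl)ethyl]phenoxy}-1-methoxybenzene
Product: 14 marchantin H tri-O-methyl ether, via alkylborane 13 (not isolated)
Conditions: 9-BBN (1.5 equiv), THF, 0 °C to rt; then syringe-pump addition to Pd(OAc)2 (15 mol%), SPhos (30 mol%), aq. K3PO4 (3 equiv), THF, 65 °C (final 2 mM)
Reagents that add atoms: 9-borabicyclo[3.3.1]nonane (9-BBN), B1C2CCCC1CCC2 (its boron and bicycle are carried in 13 only; 14 keeps one hydrogen from it)
Why: 9-BBN adds across the ring D vinyl group in a concerted syn, anti-Markovnikov fashion, so boron sits on the terminal carbon of alkylborane 13; zerovalent palladium then inserts into the only C–Br bond (ring A, para to methoxy), the phosphate-activated borinate hands its primary alkyl group to the arylpalladium bromide, and reductive elimination forms the C(sp3)–C(sp2) bond. The closest known reaction type is the one-pot hydroboration/B-alkyl Suzuki–Miyaura macrocyclisation. One ring is closed, the 18-membered macrocycle, by end-to-end intramolecular cross-coupling through a palladacycle that holds both chain termini. No stereocentre is formed. The step needs regioselective hydroboration, which the bulk of 9-BBN and the polarisation of the styrene secure, a single site of oxidative addition, which the lone C–Br bond secures, and ring closure in preference to oligomerisation, which slow addition into a dilute catalyst solution and the bent 1,2-linkage at ring C and 1,3-linkages at rings A and D (they fold the chain so that its ends approach) should secure. β-Hydride elimination from the alkylpalladium intermediate is countered by the bulky, electron-rich SPhos ligand, which speeds reductive elimination.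

Step 9
Reactants: 14 marchantin H tri-O-methyl ether
Product: 15 marchantin H
Conditions: BBr3, CH2Cl2, −78 °C to rt; then H2O
Reagents that add atoms: none
Why: Lewis acid ether cleavage: BBr3 coordinates each methoxy oxygen and bromide removes the methyl group by SN2, whereas the two diaryl ether bonds, which offer no sp3 carbon for attack, survive; hydrolysis of the aryl borates frees the three phenols.

**Compound list**

1 | 5-bromo-2-methoxyphenol | COc1ccc(Br)cc1O | starting material
2 | 4-fluorobenzaldehyde | O=Cc1ccc(F)cc1 | starting material
3 | 4-(5-bromo-2-methoxyphenoxy)benzaldehyde | COc1ccc(Br)cc1Oc1ccc(C=O)cc1 | intermediate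
4 | [4-(5-bromo-2-methoxyphenoxy)phenyl]methanol | COc1ccc(Br)cc1Oc1ccc(CO)cc1 | intermediate
5 | {[4-(5-bromo-2-methoxyphenoxy)phenyl]methyl}triphenylphosphonium bromide | COc1ccc(Br)cc1Oc1ccc(C[P+](c2ccccc2)(c2ccccc2)c2ccccc2)cc1.[Br-] | intermediate
6 | 2-fluoro-3,4-dimethoxybenzaldehyde | COc1ccc(C=O)c(F)c1OC | starting material
7 | 3-iodophenol | Oc1cccc(I)c1 | starting material
8 | 2-(3-iodophenoxy)-3,4-dimethoxybenzaldehyde | COc1ccc(C=O)c(Oc2cccc(I)c2)c1OC | intermediate
9 | [4-(5-bromo-2-methoxyphenoxy)benzylidene]triphenylphosphorane (ylide formed in the flask, not isolated) | COc1ccc(Br)cc1Oc1ccc(C=P(c2ccccc2)(c2ccccc2)c2ccccc2)cc1 | intermediate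
10 | 4-bromo-2-{4-[2-(2-(3-iodophenoxy)-3,4-dimethoxyphenyl)ethenyl]phenoxy}-1-methoxybenzene (E/Z mixture, double bond geometry not defined) | COc1ccc(Br)cc1Oc1ccc(C=Cc2ccc(OC)c(OC)c2Oc2cccc(I)c2)cc1 | intermediate
11 | 4-bromo-2-{4-[2-(2-(3-iodophenoxy)-3,4-dimethoxyphenyl)ethyl]phenoxy}-1-methoxybenzene | COc1ccc(Br)cc1Oc1ccc(CCc2ccc(OC)c(OC)c2Oc2cccc(I)c2)cc1 | intermediate
12 | 4-bromo-2-{4-[2-(2-(3-ethenylphenoxy)-3,4-dimethoxyphenyl)ethyl]phenoxy}-1-methoxybenzene | COc1ccc(Br)cc1Oc1ccc(CCc2ccc(OC)c(OC)c2Oc2cccc(C=C)c2)cc1 | intermediate
13 | 9-{2-[3-(6-{2-[4-(5-bromo-2-methoxyphenoxy)phenyl]ethyl}-2,3-dimethoxyphenoxy)phenyl]ethyl}-9-borabicyclo[3.3.1]nonane (alkylborane formed in the flask, not isolated) | COc1ccc(Br)cc1Oc1ccc(CCc2ccc(OC)c(OC)c2Oc2cccc(CCB3C4CCCC3CCC4)c2)cc1 | intermediate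
14 | marchantin H tri-O-methyl ether (18-membered macrocycle, the three phenols as methyl ethers) | COc1ccc2cc1Oc1ccc(cc1)CCc1ccc(OC)c(OC)c1Oc1cccc(c1)CC2 | intermediate
15 | marchantin H | Oc1ccc2cc1Oc1ccc(cc1)CCc1ccc(O)c(O)c1Oc1cccc(c1)CC2 | target

**Step count and risks**

Total step count: 9. Longest linear sequence: 8 steps (steps 1, 2, 3, 5, 6, 7, 8, 9); the second branch (step 4) joins at step 5.

The three steps most likely to fail are these.

Step 8 (ring closure). Intermolecular coupling may outrun ring closure and give oligomers. β-Hydride elimination or protodeboronation of 13 may return 12 or its ethyl analogue. Oxidative addition to the electron-rich C–Br bond may be slow at high dilution. The fallback sets out from 12 and comes back at 14. An intramolecular Mizoroki–Heck reaction (Pd(OAc)2, P(o-tol)3, K2CO3, Bu4NCl, DMF, 100 °C, high dilution) should join the same two carbons by carbopalladation of the vinyl group and syn β-hydride elimination. It needs no organoboron partner, and β-hydride elimination becomes the productive step. It should give the macrocyclic (E)-stilbene tri-O-methyl ether F1. Hydrogenation (H2, Pd/C, EtOAc, rt) of this halogen-free compound should then give 14.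

Step 7 (halogen discrimination). The second carbon–halogen bond may also be vinylated, or the new styrene may react with the remaining C–Br bond in a Heck-type side reaction. The fallback sets out from 11 and comes back at 12, and it replaces catalysis by a stoichiometric exchange that is selective for iodine. Iodine–magnesium exchange (iPrMgCl·LiCl, THF, −15 °C) should metalate only ring D, since the electron-rich aryl bromide does not exchange at this temperature. A DMF quench should then give 3-(6-{2-[4-(5-bromo-2-methoxyphenoxy)phenyl]ethyl}-2,3-dimethoxyphenoxy)benzaldehyde F2. Wittig methylenation (Ph3PCH3Br, KOtBu, THF, 0 °C) should convert this aldehyde into 12.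

Step 4 (diaryl ether at ring C). The substitution may be sluggish, because the para-methoxy group weakens the activation by the formyl group and the fluorine is flanked on both sides. The aldehyde may then decompose under forcing basic conditions. The fallback sets out from 6 (with 7 as before) and comes back at 8, and it exchanges the activating group for one that tolerates forcing conditions. One-pot oxime formation and dehydration (NH2OH·HCl, HCO2Na, HCO2H, reflux) should give 2-fluoro-3,4-dimethoxybenzonitrile F3. SNAr with 7 (K2CO3, NMP, 150 °C) should give 2-(3-iodophenoxy)-3,4-dimethoxybenzonitrile F4. Partial reduction (i-Bu2AlH, toluene, −78 °C; aq. HCl work-up) should return aldehyde 8.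

Further compounds

F1 | step 8 | macrocyclic (E)-stilbene tri-O-methyl ether (14 with an E double bond in the ring D–ring A bridge) | COc1ccc(/C=C/c2cccc(c2)Oc2c(OC)c(OC)ccc2CCc2ccc(cc2)O3)cc13
F2 | step 7 | 3-(6-{2-[4-(5-bromo-2-methoxyphenoxy)phenyl]ethyl}-2,3-dimethoxyphenoxy)benzaldehyde | COc1ccc(Br)cc1Oc1ccc(CCc2ccc(OC)c(OC)c2Oc2cccc(C=O)c2)cc1
F3 | step 4 | 2-fluoro-3,4-dimethoxybenzonitrile | COc1ccc(C#N)c(F)c1OC
F4 | step 4 | 2-(3-iodophenoxy)-3,4-dimethoxybenzonitrile | COc1ccc(C#N)c(Oc2cccc(I)c2)c1OC
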